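# Proposed synthesis of CNP0196568.4, (2S,3S,2''R,3''S)-4'-O-methyl-3,3''-binaringenin (23)

## The problem

The target 23 is two 5,7-dihydroxyflavanone units joined through the C3–C3'' bond, so C2, C3, C3'' and C2'' are four contiguous stereocenters on a butane chain carrying two aroyl and two aryl groups. Unit 1 (4-methoxyphenyl at C2) is 2,3-cis (2S,3S), the less stable arrangement, and unit 2 (4-hydroxyphenyl at C2'') is 2,3-trans (2''R,3''S). Equilibration would erase the cis unit, so both rings C must be closed stereospecifically. The two halves differ only in a para-methoxy against a para-hydroxy group far from the stereocenters, so any pseudo-symmetric intermediate needs a real electronic handle to decide which half becomes the cis unit. C3 and C3'' are α to ketones and epimerise with base; C2 and C2'' are lost by retro-oxa-Michael ring opening. The free phloroglucinol rings are easily oxidised, so they stay benzylated until a neutral last step. Because the four centers sit on four consecutive carbons, a six-membered carbocycle can set them all in one cycloaddition, and no center then has to induce another. The feature that makes the key step possible is ring A: O1 on C8a and the C4 carbonyl on C4a are ortho, and C4a is flanked by the C5 oxygen. This is the pattern left when a carboxylic acid C–O bond adds across a 3-alkoxyaryne.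

## Retrosynthesis

**23 from 22.** Only the five O-benzyl bonds are cut. Benzyl is chosen for every phenol except the methyl ether of the target because hydrogenolysis is neutral, and the cis unit tolerates neither the base nor the acid that other phenol protecting groups need.

**22 from 21.** Both O1–C2 bonds are cut, giving diol 21, a double aldol-type array in which each benzylic carbinol is β to a 2-hydroxyaryl ketone. Conjugate addition of the phenol to an enone would give the trans isomer in both units. A dehydrative closure that inverts each carbinol (Mitsunobu) carries the configuration of 21 into 22 without passing through an enolate. The forward step needs SN2 displacement to outrun ionisation at the anisyl carbinol.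

**21 from 19, and 19 from 17.** Each carbinol C–O bond is traded for a C–CHO bond, since a Baeyer–Villiger shift of a secondary benzylic carbon proceeds with retention. The two aldehyde carbons of 19 are then joined as an alkene, which ties the four stereocenters into cyclohexene 17. In 17 the aryl groups are cis to each other, the aroyl groups are trans, and the aroyl group next to the anisyl carbon is cis to it. Retention followed by inversion turns this pattern into the cis unit 1 and the trans unit 2. The cost is two carbons that are built in and later excised; the gain is that all four centers become a Diels–Alder problem.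

**17 from 15 and 5 (key disconnection).** In each ring A the bonds C8a–O1 and C4a–C4 are cut together. That returns diacid 15 and two equivalents of 3,5-bis(benzyloxy)benzyne 16, generated from silylaryl triflate 5. Cutting only C4a–C4 (aryl-metal addition, Friedel–Crafts) would require a later selective unmasking of one ortho oxygen. The aryne route delivers the free ortho phenol needed for ring closure and uses a diacid with no β leaving group. The forward reaction must place oxygen at the aryne carbon remote from the flanking benzyloxy group, and the acyl group must shift to carbon.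

**15 from 14, and 14 from 13.** The benzyl ether of 15 is put on after the cycloaddition. The cycloadduct 13 instead carries a para-triflyloxy group on the future unit 2 aryl ring. One hydrolytic operation then frees both acids and the phenol (14), and one O-benzylation gives 15.

**13 from 9 and 12.** The cyclohexene is opened by a Diels–Alder disconnection to the E,E-diaryl diene 9 and the fumarate-derived imide ester 12.
- A fumarate with two equal acyl groups would leave nothing to decide which diene terminus ends beside the endo acyl group. In 12 only the imide chelates the chiral copper Lewis acid, so it is both the endo group and the polarising group.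
- The more advanced bond then forms at the ester-bearing carbon, and the diene terminus that attacks is the one that leaves the better stabilised allyl cation.
- With a para-methoxy group on one aryl ring and a para-triflyloxy group on the other, the anisyl carbon ends next to the imide carbon and cis to it, as 17 requires.
- The triflate is the strongest acceptor that is still a phenol protecting group removable by hydroxide. This is why it is preferred to a benzyl ether at this stage.

**9 from 7 and 8, 7 from 6; 12 from 10 and 11; 5 from 2 and 1.** Diene 9 comes from Heck arylation of the terminal diene 7 with 4-iodophenyl triflate 8, and 7 from Wittig methylenation of 4-methoxycinnamaldehyde 6. Imide 12 comes from oxazolidinone 10 and ethyl fumaroyl chloride 11. The aryne precursor 5 comes from 3,5-bis(benzyloxy)phenol 1 by ortho-bromination (2), O-silylation, retro-Brook shift and triflation.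

## Roads not taken

**Alternative 1:** The cut is at C4''–C3'' and at C3–C4, with carbon monoxide as the source of both carbonyl carbons. The precursor is the E-configured bis(aryl ether) A2, whose two O1–C2 bonds already exist and whose A ring of unit 2 carries an iodide. Zerovalent palladium (Pd(PPh3)4) would insert into the C–I bond, CO would give an aroyl complex, a 6-exo acylpalladation would close ring C of unit 2, and a second CO with methanol would end the cascade as the methyl ester A1.
- Merits: the C2 centers come from simple carbinols set early; no carbons are excised; no invertive closure at an anisyl carbinol is needed. In these respects it is better than the chosen plan.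
- Weak points: A2 is a doubly allylic, doubly benzylic aryl ether, which zerovalent palladium can ionise to an allyl complex. The alkylpalladium formed at C3 has a β-aryloxy group and β-hydrogens, so elimination competes with the second carbonylation. The facial course of the acylpalladation rests on one remote center. Ring C of unit 1 must still be closed by acylation of an electron-rich ring with two open positions, under acid that threatens the cis unit.
- Comparison: the chosen plan sets all four centers in one well-understood cycloaddition and builds both A rings by the same operation, against the shorter redox path of Alternative 1.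

**Alternative 2:** The cut is at C4–C4a and C4''–C4a''. The cis-fused bis-lactone A4 (anisyl endo, aryl exo) would be opened by two equivalents of the aryllithium A5 to give diol diketone A3.
- Merits: the lactone rings hold the stereocenters, and each addition stops at the ketone because the tetrahedral intermediate is a lactol alkoxide. A3 already carries both carbinols, and aryllithium addition to a lactone is better precedented than a double aryne insertion. On that point it is stronger than the chosen plan.
- Weak points: A4 as a single enantiomer with unlike endo and exo aryl groups has no short source, and would most plausibly come from the same cyclohexene by the same excision. Opening releases a β-alkoxide ketone under strongly basic conditions, inviting retro-aldol cleavage. A 2,6-disubstituted aryllithium adds slowly to a hindered lactone. A3 needs a selective ortho-debenzylation before it reaches the stage of 21.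
- Comparison: the aryne insertion acts before the carbinols exist, so no aldolate is exposed to strong base, and it gives the free ortho phenol directly.

**Alternative 3:** The same cyclohexene is cut by a Diels–Alder reaction, but the dienophile A7 already carries both aroyl groups. With diene A8 and a chiral oxazaborolidinium catalyst it would give A6 in one step.
- Merits: hydrolysis, benzylation and the aryne step disappear, about three steps. If the cycloaddition worked with good selectivity this road would be better in step economy.
- Weak points: the two carbonyl groups of A7 are equal, so endo selection and the pairing of diene termini depend on which carbonyl the catalyst happens to bind. The 2,4,6-trioxygenated aroyl groups are bulky, electron-rich and weakly Lewis basic, which makes A7 a poor partner for an already sluggish 1,4-diaryl diene. A6 still needs ortho-debenzylation at each ketone.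
- Comparison: the chosen plan uses a small dienophile with two-point binding, whose polarisation is unambiguous, and brings in the bulky aroyl groups afterwards, already carrying their free phenols.

Key step: step 9

## Route

Assumption: compounds 1, 8 and 11 are taken as purchased, and the (S,S)-ligand in step 6 is assigned from the square-planar chelate model of the copper–imide complex.

Step 1
Reactants: 1 3,5-bis(benzyloxy)phenol
Product: 2 2-bromo-3,5-bis(benzyloxy)phenol
Conditions: NBS, i-Pr2NH (cat.), CH2Cl2, −78 to 0 °C
Reagents that add atoms: N-bromosuccinimide, O=C1CCC(=O)N1Br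
Why: Amine-mediated electrophilic bromination of a phenol goes ortho to the hydroxyl group; the two ortho positions are equivalent, and any para isomer is removed at this stage.

Step 2
Reactants: 2 2-bromo-3,5-bis(benzyloxy)phenol
Product: 5 3,5-bis(benzyloxy)-2-(trimethylsilyl)phenyl trifluoromethanesulfonate, via aryl trimethylsilyl ether 3 (not isolated), via lithium 2-silylphenoxide 4 (not isolated)
Conditions: HMDS, THF, reflux, concentrate; n-BuLi, THF, −100 °C; Tf2O, −100 °C to rt
Reagents that add atoms: hexamethyldisilazane, C[Si](C)(C)N[Si](C)(C)C; trifluoromethanesulfonic anhydride, O=S(=O)(OS(=O)(=O)C(F)(F)F)C(F)(F)F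
Why: O-silylation, bromine–lithium exchange and retro-Brook (oxygen to carbon) silyl shift put silicon on the carbon between the two oxygens; the phenoxide is then triflated, the standard sequence to 2-silylaryl triflates.

Step 3
Reactants: 6 (E)-4-methoxycinnamaldehyde
Product: 7 (E)-1-(4-methoxyphenyl)buta-1,3-diene
Conditions: Ph3PCH3Br, KOt-Bu, THF, 0 °C to rt
Reagents that add atoms: methyltriphenylphosphonium bromide, C[P+](c1ccccc1)(c1ccccc1)c1ccccc1.[Br-]
Why: Wittig methylenation with the non-stabilised ylide; the existing E-alkene is untouched.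

Step 4
Reactants: 7 (E)-1-(4-methoxyphenyl)buta-1,3-diene; 8 4-iodophenyl trifluoromethanesulfonate
Product: 9 4-[(1E,3E)-4-(4-methoxyphenyl)buta-1,3-dien-1-yl]phenyl trifluoromethanesulfonate
Conditions: Pd(OAc)2 (cat.), Bu4NCl, NaHCO3, DMF, 60 °C
Reagents that add atoms: none
Why: Heck arylation of a terminal diene: the arylpalladium adds at the unsubstituted terminus and β-hydride elimination restores conjugation as the E,E-diene; without phosphine only the C–I bond reacts and the triflate is a spectator.

Step 5
Reactants: 10 1,3-oxazolidin-2-one; 11 ethyl (2E)-4-chloro-4-oxobut-2-enoate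
Product: 12 ethyl (2E)-4-oxo-4-(2-oxo-1,3-oxazolidin-3-yl)but-2-enoate
Conditions: n-BuLi, THF, −78 °C; then 11, −78 to 0 °C
Reagents that add atoms: none
Why: N-acylation of the lithiated oxazolidinone by the acid chloride, the usual preparation of N-enoyl oxazolidinones.

Step 6
Reactants: 9 4-[(1E,3E)-4-(4-methoxyphenyl)buta-1,3-dien-1-yl]phenyl trifluoromethanesulfonate; 12 ethyl (2E)-4-oxo-4-(2-oxo-1,3-oxazolidin-3-yl)but-2-enoate
Product: 13 ethyl (1R,2S,5R,6R)-5-(4-methoxyphenyl)-6-[(2-oxo-1,3-oxazolidin-3-yl)carbonyl]-2-{4-[(trifluoromethanesulfonyl)oxy]phenyl}cyclohex-3-ene-1-carboxylate (aryl groups cis; imide cis to both aryl groups and next to the anisyl carbon; ester trans)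
Conditions: [Cu((S,S)-t-Bu-box)](SbF6)2 (10 mol %; t-Bu-box = 2,2'-(propane-2,2-diyl)bis[(4S)-4-tert-butyl-4,5-dihydro-1,3-oxazole]), CH2Cl2, rt
Reagents that add atoms: none
Why: Enantioselective Diels–Alder reaction of an N-enoyl oxazolidinone chelated to cationic divalent copper: the chelated imide is endo, so it ends cis to both aryl groups; the more advanced bond joins the ester-bearing carbon to the triflyloxyphenyl terminus because the developing allyl cation is then stabilised by the anisyl group, which puts the imide next to the anisyl carbon; the tert-butyl group shields the Si face at the imide α-carbon, so all four centers are set by Re-face, endo addition.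

Step 7
Reactants: 13 the Diels–Alder adduct
Product: 14 (1R,2R,3S,6R)-3-(4-hydroxyphenyl)-6-(4-methoxyphenyl)cyclohex-4-ene-1,2-dicarboxylic acid
Conditions: LiOH, H2O2, THF/H2O, 0 °C; Na2SO3; then LiOH, 45 °C; HCl
Reagents that add atoms: lithium hydroxide, [Li+].[OH-]; hydrogen peroxide, OO
Why: Hydroperoxide cleaves the imide at the exocyclic carbonyl, hydroxide saponifies the ethyl ester and attacks sulfur of the aryl triflate to free the phenol; carboxylate formation protects both α-centers, whose present arrangement (three substituents equatorial) is also the most stable single epimer.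

Step 8
Reactants: 14 the hydroxyphenyl diacid
Product: 15 (1R,2R,3S,6R)-3-[4-(benzyloxy)phenyl]-6-(4-methoxyphenyl)cyclohex-4-ene-1,2-dicarboxylic acid
Conditions: BnBr, KOH, EtOH/H2O, 70 °C; then KOH, reflux; HCl
Reagents that add atoms: benzyl bromide, BrCc1ccccc1
Why: Williamson etherification: in aqueous ethanol the phenoxide of the trianion is far more nucleophilic than the solvated carboxylates, and any benzyl ester formed is saponified in the same pot.

Step 9
Reactants: 15 the benzyloxyphenyl diacid; 5 3,5-bis(benzyloxy)-2-(trimethylsilyl)phenyl trifluoromethanesulfonate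
Product: 17 {(1R,2R,3S,6R)-3-[4-(benzyloxy)phenyl]-6-(4-methoxyphenyl)cyclohex-4-ene-1,2-diyl}bis{[2,4-bis(benzyloxy)-6-hydroxyphenyl]methanone}, via 3,5-bis(benzyloxy)benzyne 16 (not isolated)
Conditions: 5 (3 equiv), CsF (8 equiv), THF, 125 °C, sealed tube
Reagents that add atoms: none
Why: Fluoride removes the silyl group of 5 and triflate leaves, giving aryne 16; each caesium carboxylate of 15 adds through oxygen to the aryne carbon remote from the flanking benzyloxy group, and the aryl anion formed beside that group attacks the adjacent aryl ester carbonyl through a four-membered transition state that opens to the 2-acylphenoxide. The closest known reaction type is the intermolecular insertion of arynes into the C–O bond of carboxylic acids in hot THF to give 2-hydroxyaryl ketones, used here once at each carboxyl group. No ring is closed and no stereocenter is formed; the four existing centers are spectators because carboxylates do not enolise, the diacid has no β leaving group, and the product ketones are present as chelated phenoxides. The selectivity needed is the aryne regiochemistry, secured by the inductive effect and ring distortion caused by the benzyloxy group next to the triple bond, which sends the nucleophile to the distal carbon and the acyl group to the proximal one, the sense known for this aryne in other acyl-transfer reactions; the new phenol oxygens are therefore O1 and O1'' and the ring pattern is 5,7-dioxygenated. The second requirement, C-acylation instead of simple O-arylation, is favoured by the aprotic medium and high temperature, which let the acyl shift outrun protonation of the aryl anion. The excess of 5 is kept moderate so that the product phenoxides are not arylated.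

Step 10
Reactants: 17 the cyclohexene bis(2-hydroxyaryl ketone)
Product: 19 (2R,3R,4R,5S)-5-[4-(benzyloxy)phenyl]-3,4-bis[2,4-bis(benzyloxy)-6-hydroxybenzoyl]-2-(4-methoxyphenyl)hexanedial, via secondary ozonide 18 (not isolated)
Conditions: O3, CH2Cl2, −78 °C (Sudan Red 7B end point); PPh3, −78 °C to rt; used crude
Reagents that add atoms: ozone, [O-][O+]=O
Why: Ozonolysis with reductive work-up cleaves the only alkene, which reacts much faster than the acyl-deactivated aromatic rings; cold, neutral conditions keep the two α-aryl aldehyde centers intact.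

Step 11
Reactants: 19 the dialdehyde
Product: 21 (1R,2S,3S,4S)-4-[4-(benzyloxy)phenyl]-2,3-bis[2,4-bis(benzyloxy)-6-hydroxybenzoyl]-1-(4-methoxyphenyl)butane-1,4-diol, via bis(formate) 20 (not isolated)
Conditions: mCPBA, NaHCO3, CH2Cl2, 0 °C to rt; then KHCO3, MeOH, 0 °C
Reagents that add atoms: 3-chloroperbenzoic acid, OOC(=O)c1cccc(Cl)c1
Why: Baeyer–Villiger oxidation of α-branched aldehydes: the secondary benzylic carbon migrates to oxygen with retention in preference to hydride, and aldehydes react far faster than the hindered, hydrogen-bonded aryl ketones; the formates are removed by mild methanolysis so the aldol units are not exposed to retro-aldol conditions.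

Step 12
Reactants: 21 the diol
Product: 22 (2S,3S)-5,7-bis(benzyloxy)-3-{(2R,3S)-5,7-bis(benzyloxy)-2-[4-(benzyloxy)phenyl]-4-oxo-3,4-dihydro-2H-chromen-3-yl}-2-(4-methoxyphenyl)-2,3-dihydro-4H-chromen-4-one
Conditions: PPh3, DIAD, THF, 0 °C to rt
Reagents that add atoms: none
Why: Double intramolecular Mitsunobu etherification, each a six-membered closure by the ortho phenol with inversion at the benzylic carbinol (1R to 2S, 4S to 2''R); the acyl-bearing carbon next to each carbinol disfavours ionisation, and the non-basic medium spares the cis unit.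

Step 13
Reactants: 22 the penta-O-benzyl biflavanone
Product: 23 (2S,3S)-5,7-dihydroxy-3-[(2R,3S)-5,7-dihydroxy-2-(4-hydroxyphenyl)-4-oxo-3,4-dihydro-2H-chromen-3-yl]-2-(4-methoxyphenyl)-2,3-dihydro-4H-chromen-4-one (CNP0196568.4)
Conditions: H2 (1 atm), Pd/C (10%), EtOAc/MeOH, rt
Reagents that add atoms: none
Why: Hydrogenolysis of the five aryl benzyl ethers under neutral conditions leaves the methyl ether, the ketones and the four stereocenters untouched.

## Compound list

1 | 3,5-bis(benzyloxy)phenol | Oc1cc(OCc2ccccc2)cc(OCc2ccccc2)c1 | starting material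
2 | 2-bromo-3,5-bis(benzyloxy)phenol | Oc1cc(OCc2ccccc2)cc(OCc2ccccc2)c1Br | intermediate
3 | [2-bromo-3,5-bis(benzyloxy)phenoxy]trimethylsilane | C[Si](C)(C)Oc1cc(OCc2ccccc2)cc(OCc2ccccc2)c1Br | intermediate (not isolated)
4 | lithium 3,5-bis(benzyloxy)-2-(trimethylsilyl)phenoxide | [Li+].[O-]c1cc(OCc2ccccc2)cc(OCc2ccccc2)c1[Si](C)(C)C | intermediate (not isolated)
5 | 3,5-bis(benzyloxy)-2-(trimethylsilyl)phenyl trifluoromethanesulfonate | C[Si](C)(C)c1c(OCc2ccccc2)cc(OCc2ccccc2)cc1OS(=O)(=O)C(F)(F)F | intermediate
6 | (E)-4-methoxycinnamaldehyde | COc1ccc(/C=C/C=O)cc1 | starting material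
7 | (E)-1-(4-methoxyphenyl)buta-1,3-diene | COc1ccc(/C=C/C=C)cc1 | intermediate
8 | 4-iodophenyl trifluoromethanesulfonate | FC(F)(F)S(=O)(=O)Oc1ccc(I)cc1 | starting material
9 | 4-[(1E,3E)-4-(4-methoxyphenyl)buta-1,3-dien-1-yl]phenyl trifluoromethanesulfonate | COc1ccc(/C=C/C=C/c2ccc(OS(=O)(=O)C(F)(F)F)cc2)cc1 | intermediate
10 | 1,3-oxazolidin-2-one | O=C1NCCO1 | starting material
11 | ethyl (2E)-4-chloro-4-oxobut-2-enoate | CCOC(=O)/C=C/C(Cl)=O | starting material
12 | ethyl (2E)-4-oxo-4-(2-oxo-1,3-oxazolidin-3-yl)but-2-enoate | CCOC(=O)/C=C/C(=O)N1CCOC1=O | intermediate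
13 | ethyl (1R,2S,5R,6R)-5-(4-methoxyphenyl)-6-[(2-oxo-1,3-oxazolidin-3-yl)carbonyl]-2-{4-[(trifluoromethanesulfonyl)oxy]phenyl}cyclohex-3-ene-1-carboxylate | COc1ccc(cc1)[C@@H]1C=C[C@H](c2ccc(OS(=O)(=O)C(F)(F)F)cc2)[C@@H](C(=O)OCC)[C@@H]1C(=O)N1CCOC1=O | intermediate
14 | (1R,2R,3S,6R)-3-(4-hydroxyphenyl)-6-(4-methoxyphenyl)cyclohex-4-ene-1,2-dicarboxylic acid | COc1ccc(cc1)[C@@H]1C=C[C@H](c2ccc(O)cc2)[C@@H](C(O)=O)[C@@H]1C(O)=O | intermediate
15 | (1R,2R,3S,6R)-3-[4-(benzyloxy)phenyl]-6-(4-methoxyphenyl)cyclohex-4-ene-1,2-dicarboxylic acid | COc1ccc(cc1)[C@@H]1C=C[C@H](c2ccc(OCc3ccccc3)cc2)[C@@H](C(O)=O)[C@@H]1C(O)=O | intermediate (key-step precursor)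
16 | 3,5-bis(benzyloxy)benzyne | C1#CC(OCc2ccccc2)=CC(OCc2ccccc2)=C1 | intermediate (not isolated)
17 | {(1R,2R,3S,6R)-3-[4-(benzyloxy)phenyl]-6-(4-methoxyphenyl)cyclohex-4-ene-1,2-diyl}bis{[2,4-bis(benzyloxy)-6-hydroxyphenyl]methanone} | COc1ccc(cc1)[C@@H]1C=C[C@H](c2ccc(OCc3ccccc3)cc2)[C@@H](C(=O)c2c(O)cc(OCc3ccccc3)cc2OCc2ccccc2)[C@@H]1C(=O)c1c(O)cc(OCc2ccccc2)cc1OCc1ccccc1 | intermediate (key-step product)
18 | secondary ozonide of 17 (6,7,8-trioxabicyclo[3.2.1]octane; the two acetal carbons form as a mixture and are left undefined) | COc1ccc(cc1)[C@@H]1C2OOC(O2)[C@H](c2ccc(OCc3ccccc3)cc2)[C@@H](C(=O)c2c(O)cc(OCc3ccccc3)cc2OCc2ccccc2)[C@@H]1C(=O)c1c(O)cc(OCc2ccccc2)cc1OCc1ccccc1 | intermediate (not isolated)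
19 | (2R,3R,4R,5S)-5-[4-(benzyloxy)phenyl]-3,4-bis[2,4-bis(benzyloxy)-6-hydroxybenzoyl]-2-(4-methoxyphenyl)hexanedial | COc1ccc(cc1)[C@H](C=O)[C@@H](C(=O)c1c(O)cc(OCc2ccccc2)cc1OCc1ccccc1)[C@H](C(=O)c1c(O)cc(OCc2ccccc2)cc1OCc1ccccc1)[C@H](C=O)c1ccc(OCc2ccccc2)cc1 | intermediate
20 | (1R,2S,3S,4S)-4-[4-(benzyloxy)phenyl]-2,3-bis[2,4-bis(benzyloxy)-6-hydroxybenzoyl]-1-(4-methoxyphenyl)butane-1,4-diyl diformate | COc1ccc(cc1)[C@H](OC=O)[C@@H](C(=O)c1c(O)cc(OCc2ccccc2)cc1OCc1ccccc1)[C@H](C(=O)c1c(O)cc(OCc2ccccc2)cc1OCc1ccccc1)[C@H](OC=O)c1ccc(OCc2ccccc2)cc1 | intermediate (not isolated)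
21 | (1R,2S,3S,4S)-4-[4-(benzyloxy)phenyl]-2,3-bis[2,4-bis(benzyloxy)-6-hydroxybenzoyl]-1-(4-methoxyphenyl)butane-1,4-diol | COc1ccc(cc1)[C@H](O)[C@@H](C(=O)c1c(O)cc(OCc2ccccc2)cc1OCc1ccccc1)[C@H](C(=O)c1c(O)cc(OCc2ccccc2)cc1OCc1ccccc1)[C@H](O)c1ccc(OCc2ccccc2)cc1 | intermediate
22 | (2S,3S)-5,7-bis(benzyloxy)-3-{(2R,3S)-5,7-bis(benzyloxy)-2-[4-(benzyloxy)phenyl]-4-oxo-3,4-dihydro-2H-chromen-3-yl}-2-(4-methoxyphenyl)-2,3-dihydro-4H-chromen-4-one | COc1ccc([C@H]2Oc3cc(OCc4ccccc4)cc(OCc4ccccc4)c3C(=O)[C@H]2[C@@H]2C(=O)c3c(OCc4ccccc4)cc(OCc4ccccc4)cc3O[C@H]2c2ccc(OCc3ccccc3)cc2)cc1 | intermediate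
23 | (2S,3S)-5,7-dihydroxy-3-[(2R,3S)-5,7-dihydroxy-2-(4-hydroxyphenyl)-4-oxo-3,4-dihydro-2H-chromen-3-yl]-2-(4-methoxyphenyl)-2,3-dihydro-4H-chromen-4-one | COc1ccc([C@H]2Oc3cc(O)cc(O)c3C(=O)[C@H]2[C@@H]2C(=O)c3c(O)cc(O)cc3O[C@H]2c2ccc(O)cc2)cc1 | target

## Step count and least certain steps

Total: 13 steps. Longest linear sequence: 10 steps (steps 3, 4, 6, 7, 8, 9, 10, 11, 12, 13, from 6).

**Step 9 (key step).** The most likely failure is protonation of the ortho-aryl anion before the acyl shift, which leaves aryl esters at one or both carboxyl groups. The secondary, ring-bound acyl groups slow the four-membered shift, and the anion is stabilised by the flanking benzyloxy group. A second drain is arylation of the product phenoxides by surplus aryne. The fallback forms only the C4a–C4 bonds by known chemistry. It sets out from 15, which is converted to the bis(N-methoxy-N-methylamide) F1 (N,O-dimethylhydroxylamine, carbodiimide coupling). F1 is treated with 2,4,6-tris(benzyloxy)phenyllithium F2, made from 1,3,5-tris(benzyloxy)benzene and n-BuLi, to give the bis[2,4,6-tris(benzyloxy)phenyl] diketone F3. MgBr2·OEt2 then removes the one chelated ortho benzyl group of each ring, and the route is rejoined at 17.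

**Step 6.** Two processes may fail: poor discrimination between the two diene termini, which would put the imide next to the triflyloxyphenyl carbon, and a slow reaction of the 1,4-diaryl diene under the mild catalyst. The fallback replaces catalyst control by a stoichiometric auxiliary and a stronger Lewis acid. It sets out from 9, which is combined with (4R)-4-benzyl-3-[(2E)-4-ethoxy-4-oxobut-2-enoyl]-1,3-oxazolidin-2-one F4 (from (R)-4-benzyloxazolidin-2-one and 11) and Et2AlCl in CH2Cl2 at −78 to −30 °C. The cationic aluminium chelate is more reactive and more polarised, and the benzyl group covers the Si face. The product is the auxiliary-bearing adduct F5, which is hydrolysed as in step 7 to rejoin the route at 14.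

**Step 11.** The likely problems are peracid attack on the electron-rich hydroxyaryl ketone rings (aryl migration or ring hydroxylation) and enolisation of the α-aryl aldehydes assisted by the neighbouring phenols. The fallback masks the phenols before the oxidations. It sets out from 17, which is acetylated (Ac2O, pyridine, DMAP) to the bis(acetate) F6. Ozonolysis through its ozonide F7 gives the dialdehyde bis(acetate) F8, and peracid oxidation gives the bis(formate) bis(acetate) F9. Methanolysis (K2CO3, MeOH, 0 °C) removes formates and acetates together and rejoins the route at 21.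

**Step 10.** Ozone may attack the benzyl ethers and oxygenated rings once the hindered alkene is consumed, or cleavage may be incomplete if the reaction is stopped early. The fallback avoids ozone. It sets out from 17, which is dihydroxylated (OsO4 cat., NMO, acetone/H2O) to the cis-diol F10, expected anti to the two aryl groups. Glycol cleavage with NaIO4 on silica in CH2Cl2 rejoins the route at 19.

**Step 13.** Prolonged exposure may cleave the benzylic C2–O1 bonds reductively, opening ring C to dihydrochalcones. The fallback is Lewis-acid debenzylation with a cation scavenger (BCl3, pentamethylbenzene, CH2Cl2, −78 °C), which spares the aryl methyl ether. It sets out from 22 and arrives directly at 23 with no new compound.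

## Further compounds

F1 | step 9 | (1R,2R,3S,6R)-3-[4-(benzyloxy)phenyl]-N1,N2-dimethoxy-6-(4-methoxyphenyl)-N1,N2-dimethylcyclohex-4-ene-1,2-dicarboxamide | COc1ccc(cc1)[C@@H]1C=C[C@H](c2ccc(OCc3ccccc3)cc2)[C@@H](C(=O)N(C)OC)[C@@H]1C(=O)N(C)OC
F2 | step 9 | 2,4,6-tris(benzyloxy)phenyllithium | [Li]c1c(OCc2ccccc2)cc(OCc2ccccc2)cc1OCc1ccccc1
F3 | step 9 | {(1R,2R,3S,6R)-3-[4-(benzyloxy)phenyl]-6-(4-methoxyphenyl)cyclohex-4-ene-1,2-diyl}bis{[2,4,6-tris(benzyloxy)phenyl]methanone} | COc1ccc(cc1)[C@@H]1C=C[C@H](c2ccc(OCc3ccccc3)cc2)[C@@H](C(=O)c2c(OCc3ccccc3)cc(OCc3ccccc3)cc2OCc2ccccc2)[C@@H]1C(=O)c1c(OCc2ccccc2)cc(OCc2ccccc2)cc1OCc1ccccc1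
F4 | step 6 | (4R)-4-benzyl-3-[(2E)-4-ethoxy-4-oxobut-2-enoyl]-1,3-oxazolidin-2-one | CCOC(=O)/C=C/C(=O)N1[C@H](Cc2ccccc2)COC1=O
F5 | step 6 | ethyl (1R,2S,5R,6R)-6-{[(4R)-4-benzyl-2-oxo-1,3-oxazolidin-3-yl]carbonyl}-5-(4-methoxyphenyl)-2-{4-[(trifluoromethanesulfonyl)oxy]phenyl}cyclohex-3-ene-1-carboxylate | COc1ccc(cc1)[C@@H]1C=C[C@H](c2ccc(OS(=O)(=O)C(F)(F)F)cc2)[C@@H](C(=O)OCC)[C@@H]1C(=O)N1[C@H](Cc2ccccc2)COC1=O
F6 | step 11 | bis(O-acetate) of 17 at the two chelated phenols | COc1ccc(cc1)[C@@H]1C=C[C@H](c2ccc(OCc3ccccc3)cc2)[C@@H](C(=O)c2c(OC(C)=O)cc(OCc3ccccc3)cc2OCc2ccccc2)[C@@H]1C(=O)c1c(OC(C)=O)cc(OCc2ccccc2)cc1OCc1ccccc1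
F7 | step 11 | secondary ozonide of F6 (acetal carbons undefined) | COc1ccc(cc1)[C@@H]1C2OOC(O2)[C@H](c2ccc(OCc3ccccc3)cc2)[C@@H](C(=O)c2c(OC(C)=O)cc(OCc3ccccc3)cc2OCc2ccccc2)[C@@H]1C(=O)c1c(OC(C)=O)cc(OCc2ccccc2)cc1OCc1ccccc1
F8 | step 11 | bis(O-acetate) of dialdehyde 19 | COc1ccc(cc1)[C@H](C=O)[C@@H](C(=O)c1c(OC(C)=O)cc(OCc2ccccc2)cc1OCc1ccccc1)[C@H](C(=O)c1c(OC(C)=O)cc(OCc2ccccc2)cc1OCc1ccccc1)[C@H](C=O)c1ccc(OCc2ccccc2)cc1
F9 | step 11 | bis(O-acetate) of bis(formate) 20 | COc1ccc(cc1)[C@H](OC=O)[C@@H](C(=O)c1c(OC(C)=O)cc(OCc2ccccc2)cc1OCc1ccccc1)[C@H](C(=O)c1c(OC(C)=O)cc(OCc2ccccc2)cc1OCc1ccccc1)[C@H](OC=O)c1ccc(OCc2ccccc2)cc1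
F10 | step 10 | 4,5-cis-diol of 17 (both hydroxyl groups anti to the aryl groups) | COc1ccc(cc1)[C@@H]1[C@@H](O)[C@@H](O)[C@H](c2ccc(OCc3ccccc3)cc2)[C@@H](C(=O)c2c(O)cc(OCc3ccccc3)cc2OCc2ccccc2)[C@@H]1C(=O)c1c(O)cc(OCc2ccccc2)cc1OCc1ccccc1
F0 | step 13 | none | none
A1 | alternative 1 | methyl 3-[3,5-bis(benzyloxy)phenoxy]-2-{5,7-bis(benzyloxy)-2-[4-(benzyloxy)phenyl]-4-oxochroman-3-yl}-3-(4-methoxyphenyl)propanoate | COc1ccc(cc1)[C@@H](Oc1cc(OCc2ccccc2)cc(OCc2ccccc2)c1)[C@@H](C(=O)OC)[C@@H]1C(=O)c2c(OCc3ccccc3)cc(OCc3ccccc3)cc2O[C@H]1c1ccc(OCc2ccccc2)cc1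
A2 | alternative 1 | (E)-1-[4-(benzyloxy)phenyl]-1-[3,5-bis(benzyloxy)-2-iodophenoxy]-4-[3,5-bis(benzyloxy)phenoxy]-4-(4-methoxyphenyl)but-2-ene | COc1ccc(cc1)[C@@H](Oc1cc(OCc2ccccc2)cc(OCc2ccccc2)c1)/C=C/[C@@H](Oc1cc(OCc2ccccc2)cc(OCc2ccccc2)c1I)c1ccc(OCc2ccccc2)cc1
A3 | alternative 2 | 1-[4-(benzyloxy)phenyl]-4-(4-methoxyphenyl)-2,3-bis[2,4,6-tris(benzyloxy)benzoyl]butane-1,4-diol | COc1ccc(cc1)[C@H](O)[C@@H](C(=O)c1c(OCc2ccccc2)cc(OCc2ccccc2)cc1OCc1ccccc1)[C@H](C(=O)c1c(OCc2ccccc2)cc(OCc2ccccc2)cc1OCc1ccccc1)[C@H](O)c1ccc(OCc2ccccc2)cc1
A4 | alternative 2 | cis-fused 8-[4-(benzyloxy)phenyl]-4-(4-methoxyphenyl)-3,7-dioxabicyclo[3.3.0]octane-2,6-dione (anisyl endo, aryl exo) | COc1ccc(cc1)[C@@H]1OC(=O)[C@H]2[C@@H]1C(=O)O[C@@H]2c1ccc(OCc2ccccc2)cc1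
A5 | alternative 2 | 2,4,6-tris(benzyloxy)phenyllithium | [Li]c1c(OCc2ccccc2)cc(OCc2ccccc2)cc1OCc1ccccc1
A6 | alternative 3 | cis-3-[4-(benzyloxycarbonyloxy)phenyl]-6-(4-methoxyphenyl)-trans-4,5-bis[2,4,6-tris(benzyloxy)benzoyl]cyclohexene | COc1ccc(cc1)[C@@H]1C=C[C@H](c2ccc(OC(=O)OCc3ccccc3)cc2)[C@@H](C(=O)c2c(OCc3ccccc3)cc(OCc3ccccc3)cc2OCc2ccccc2)[C@@H]1C(=O)c1c(OCc2ccccc2)cc(OCc2ccccc2)cc1OCc1ccccc1
A7 | alternative 3 | (E)-1,4-bis[2,4,6-tris(benzyloxy)phenyl]but-2-ene-1,4-dione | O=C(/C=C/C(=O)c1c(OCc2ccccc2)cc(OCc2ccccc2)cc1OCc1ccccc1)c1c(OCc2ccccc2)cc(OCc2ccccc2)cc1OCc1ccccc1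
A8 | alternative 3 | benzyl 4-[(1E,3E)-4-(4-methoxyphenyl)buta-1,3-dien-1-yl]phenyl carbonate | COc1ccc(/C=C/C=C/c2ccc(OC(=O)OCc3ccccc3)cc2)cc1
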